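**Retrosynthetic overview**

1. Target 18 comes from its 7-O-MOM ether 17 by acetal cleavage; the MOM group keeps O7 neutral during the key step.
2. 17 comes from the acyclic 2'-hydroxyaryl ynone 15 by one base-triggered double cyclisation. Ring C closes first (phenoxide onto the ynone, O1–C2). Ring D then closes by its aryl ether bond: the tertiary alkoxide of a Z-held 3-hydroxy-3-methylbutenyl arm displaces fluoride from C4' of ring B, the carbon that becomes C8a of the 2H-chromene.
3. Enabling feature: C4' is para to C1', and C1' is bonded to C2 of ring C. Charge arriving at C1' runs through C2=C3 onto the C4 carbonyl oxygen (through C≡C–C=O before ring C closes), so the C4'–F carbon is the end of a vinylogous acyl acceptor.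
4. 15 comes from aldehyde 4 (ring A) and alkyne 11 (ring B) by acetylide addition and MnO2 oxidation; the oxidation is the switch that activates the fluoride, which is inert before it.
5. 4 comes from 5-bromo-2,4-dihydroxybenzaldehyde (MOM protection, Stille prenylation); 11 comes from 4-bromo-1-fluoro-2-iodobenzene (Sonogashira, Lindlar, Sonogashira, desilylation). Rings A and B are bought as benzenes; ring C and then ring D are formed in step 9.

Key step: step 9

Remark: the target has no stereocentre. The only stereochemical element of the route is the Z-alkene of the ring B side arm (set in step 4, later the endocyclic C3=C4 bond of ring D). The carbinol centre of 14 is formed racemic and is removed in step 8.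

**Route**

Step 1
Reactants: 1 5-bromo-2,4-dihydroxybenzaldehyde
Product: 2 5-bromo-2-hydroxy-4-(methoxymethoxy)benzaldehyde
Conditions: MOMCl (1.05 equiv), K2CO3 (1.2 equiv), acetone, 0 to 25 °C
Reagents that add atoms: chloromethyl methyl ether (MOMCl), COCCl
Why: Williamson-type O-alkylation (MOM protection), in which the 4-OH, para to the formyl group and not tied up in the hydrogen bond that holds the 2-OH to the aldehyde, is the more acidic and more nucleophilic phenol and should be protected selectively by one equivalent of MOMCl.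

Step 2
Reactants: 2 5-bromo-2-hydroxy-4-(methoxymethoxy)benzaldehyde; 3 tributyl(3-methylbut-2-en-1-yl)stannane
Product: 4 2-hydroxy-4-(methoxymethoxy)-5-(3-methylbut-2-en-1-yl)benzaldehyde
Conditions: Pd(PPh3)4 (5 mol %), DMF, 100 °C
Reagents that add atoms: none
Why: Stille coupling, in which zerovalent palladium inserts into the C–Br bond, the prenyl group is transferred from tin and reductive elimination at the unsubstituted CH2 end of the prenyl ligand should give the linear prenyl arene, while the neutral conditions tolerate the free phenol and the aldehyde.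

Step 3
Reactants: 5 4-bromo-1-fluoro-2-iodobenzene; 6 2-methylbut-3-yn-2-ol
Product: 7 4-(5-bromo-2-fluorophenyl)-2-methylbut-3-yn-2-ol
Conditions: Pd(PPh3)2Cl2 (2 mol %), CuI (4 mol %), Et3N, THF, 25 °C
Reagents that add atoms: none
Why: Sonogashira coupling, in which the C–I bond undergoes oxidative addition far faster than C–Br at room temperature and C–F is inert, so the alkynol should be installed only at the carbon ortho to fluorine.

Step 4
Reactants: 7 4-(5-bromo-2-fluorophenyl)-2-methylbut-3-yn-2-ol
Product: 8 (Z)-4-(5-bromo-2-fluorophenyl)-2-methylbut-3-en-2-ol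
Conditions: H2 (1 atm), Pd/CaCO3 poisoned with Pb(OAc)2, quinoline, EtOAc, 25 °C
Reagents that add atoms: none
Why: Lindlar semihydrogenation, in which syn delivery of both hydrogens from the poisoned palladium surface sets the Z-alkene that later holds the tertiary oxygen next to the C–F carbon, and the poisoned catalyst should leave the aryl bromide and the product alkene untouched.

Step 5
Reactants: 8 (Z)-4-(5-bromo-2-fluorophenyl)-2-methylbut-3-en-2-ol; 9 ethynyltrimethylsilane
Product: 10 (Z)-4-{2-fluoro-5-[(trimethylsilyl)ethynyl]phenyl}-2-methylbut-3-en-2-ol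
Conditions: Pd(PhCN)2Cl2 (3 mol %), P(t-Bu)3 (6 mol %), CuI (2 mol %), i-Pr2NH, dioxane, 25 °C
Reagents that add atoms: none
Why: Sonogashira coupling of an aryl bromide, which the electron-rich bulky phosphine allows at room temperature, so that the free tertiary alcohol, the Z-alkene and the unactivated C–F bond should remain spectators.

Step 6
Reactants: 10 (Z)-4-{2-fluoro-5-[(trimethylsilyl)ethynyl]phenyl}-2-methylbut-3-en-2-ol
Product: 11 (Z)-4-(5-ethynyl-2-fluorophenyl)-2-methylbut-3-en-2-ol
Conditions: K2CO3 (0.2 equiv), MeOH, 25 °C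
Reagents that add atoms: none
Why: Protodesilylation of the C(sp)–Si bond by catalytic methoxide, with no substitution of fluoride expected because the C–F carbon is para only to an alkynyl group and carries no acceptor yet.

Step 7
Reactants: 4 2-hydroxy-4-(methoxymethoxy)-5-(3-methylbut-2-en-1-yl)benzaldehyde; 11 (Z)-4-(5-ethynyl-2-fluorophenyl)-2-methylbut-3-en-2-ol
Product: 14 2-{3-[4-fluoro-3-((Z)-3-hydroxy-3-methylbut-1-en-1-yl)phenyl]-1-hydroxyprop-2-yn-1-yl}-5-(methoxymethoxy)-4-(3-methylbut-2-en-1-yl)phenol (racemic), via lithium phenoxide 12 (not isolated), via dilithiated alkynol 13 (not isolated)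
Conditions: 11 (1.2 equiv), n-BuLi (2.4 equiv), THF, −78 to −20 °C; 4, LiN(SiMe3)2 (1.0 equiv), THF, −78 °C; combine, −78 to 0 °C; aq. NH4Cl
Reagents that add atoms: none
Why: 1,2-addition of a lithium acetylide to an aldehyde, in which masking the phenol as its lithium phenoxide and the tertiary alcohol as its alkoxide avoids wasting the acetylide, and the new carbinol centre is formed racemic, which is of no consequence because step 8 removes it.

Step 8
Reactants: 14 2-{3-[4-fluoro-3-((Z)-3-hydroxy-3-methylbut-1-en-1-yl)phenyl]-1-hydroxyprop-2-yn-1-yl}-5-(methoxymethoxy)-4-(3-methylbut-2-en-1-yl)phenol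
Product: 15 3-{4-fluoro-3-[(Z)-3-hydroxy-3-methylbut-1-en-1-yl]phenyl}-1-[2-hydroxy-4-(methoxymethoxy)-5-(3-methylbut-2-en-1-yl)phenyl]prop-2-yn-1-one
Conditions: MnO2 (activated, 15 equiv), CH2Cl2, 25 °C
Reagents that add atoms: none
Why: MnO2 oxidation of a benzylic and propargylic secondary alcohol to the ynone, in which the tertiary allylic alcohol cannot be oxidised and the neutral heterogeneous conditions should leave the hydrogen-bonded 2'-hydroxy ynone uncyclised.

Step 9
Reactants: 15 3-{4-fluoro-3-[(Z)-3-hydroxy-3-methylbut-1-en-1-yl]phenyl}-1-[2-hydroxy-4-(methoxymethoxy)-5-(3-methylbut-2-en-1-yl)phenyl]prop-2-yn-1-one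
Product: 17 2-(2,2-dimethyl-2H-chromen-6-yl)-7-(methoxymethoxy)-6-(3-methylbut-2-en-1-yl)-4H-chromen-4-one, via fluoroflavone 16 (not isolated)
Conditions: KOtBu (1.1 equiv), THF, 0 to 25 °C; then KOtBu (1.1 equiv), 60 °C
Reagents that add atoms: none
Why: KOtBu deprotonates the phenol, the phenoxide adds to the β-carbon of the ynone (oxa-Michael) to close ring C in the 6-endo-dig mode, and the C3 carbanion so formed takes the proton of the tertiary OH (directly or through t-BuOH), so that the same base equivalent reappears as the side-arm alkoxide. This alkoxide, held next to C4' by the Z-alkene, adds to C4' and expels fluoride (addition–elimination SNAr, 6-exo-trig on the C4'=C5' bond), closing ring D by its aryl C–O bond, while the Meisenheimer charge at C1' is carried through C2=C3 onto the C4 carbonyl oxygen. The closest known reaction types are the base-mediated cyclisation of 2'-hydroxyaryl ynones to flavones in aprotic media and the intramolecular SNAr etherification of fluoroarenes by tethered alkoxides used for chromans. No stereocentre is formed, and the Z-alkene from step 4 becomes the endocyclic C3=C4 bond of ring D. The selectivities needed are 6-endo over 5-exo closure of ring C (the aurone mode), secured by the aprotic potassium phenoxide conditions and the polarisation of the ynone, and attack at C4' instead of C2 of ring C or of a second molecule, secured by the cis geometry that lets the oxygen reach only C4', by fluoride being the only leaving group, and by the MOM ether, which stops O7 from becoming a phenoxide that would cancel the acceptor.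

Step 10
Reactants: 17 2-(2,2-dimethyl-2H-chromen-6-yl)-7-(methoxymethoxy)-6-(3-methylbut-2-en-1-yl)-4H-chromen-4-one
Product: 18 kanzonol E, 2-(2,2-dimethyl-2H-chromen-6-yl)-7-hydroxy-6-(3-methylbut-2-en-1-yl)-4H-chromen-4-one
Conditions: 3 M aq. HCl, MeOH–THF, 40 °C
Reagents that add atoms: none
Why: Acid-catalysed acetal cleavage (MOM removal) by transfer of the methoxymethyl group to methanol, under dilute acid and mild temperature that ortho-prenyl phenols and 2,2-dimethylchromenes are expected to survive.

**Compound list**

1 | 5-bromo-2,4-dihydroxybenzaldehyde | O=Cc1cc(Br)c(O)cc1O | starting material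
2 | 5-bromo-2-hydroxy-4-(methoxymethoxy)benzaldehyde | O=Cc1cc(Br)c(OCOC)cc1O | intermediate
3 | tributyl(3-methylbut-2-en-1-yl)stannane | CCCC[Sn](CCCC)(CCCC)CC=C(C)C | starting material
4 | 2-hydroxy-4-(methoxymethoxy)-5-(3-methylbut-2-en-1-yl)benzaldehyde | O=Cc1cc(CC=C(C)C)c(OCOC)cc1O | intermediate
5 | 4-bromo-1-fluoro-2-iodobenzene | Fc1ccc(Br)cc1I | starting material
6 | 2-methylbut-3-yn-2-ol | CC(C)(O)C#C | starting material
7 | 4-(5-bromo-2-fluorophenyl)-2-methylbut-3-yn-2-ol | CC(C)(O)C#Cc1cc(Br)ccc1F | intermediate
8 | (Z)-4-(5-bromo-2-fluorophenyl)-2-methylbut-3-en-2-ol | CC(C)(O)/C=C\c1cc(Br)ccc1F | intermediate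
9 | ethynyltrimethylsilane | C#C[Si](C)(C)C | starting material
10 | (Z)-4-{2-fluoro-5-[(trimethylsilyl)ethynyl]phenyl}-2-methylbut-3-en-2-ol | CC(C)(O)/C=C\c1cc(C#C[Si](C)(C)C)ccc1F | intermediate
11 | (Z)-4-(5-ethynyl-2-fluorophenyl)-2-methylbut-3-en-2-ol | CC(C)(O)/C=C\c1cc(C#C)ccc1F | intermediate
12 | lithium 2-formyl-5-(methoxymethoxy)-4-(3-methylbut-2-en-1-yl)phenolate (not isolated) | [Li]Oc1cc(OCOC)c(CC=C(C)C)cc1C=O | intermediate
13 | dilithio derivative of 11, lithium acetylide and lithium alkoxide (not isolated) | [Li]C#Cc1ccc(F)c(/C=C\C(C)(C)O[Li])c1 | intermediate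
14 | 2-{3-[4-fluoro-3-((Z)-3-hydroxy-3-methylbut-1-en-1-yl)phenyl]-1-hydroxyprop-2-yn-1-yl}-5-(methoxymethoxy)-4-(3-methylbut-2-en-1-yl)phenol (racemic) | CC(C)=CCc1cc(C(O)C#Cc2ccc(F)c(/C=C\C(C)(C)O)c2)c(O)cc1OCOC | intermediate
15 | 3-{4-fluoro-3-[(Z)-3-hydroxy-3-methylbut-1-en-1-yl]phenyl}-1-[2-hydroxy-4-(methoxymethoxy)-5-(3-methylbut-2-en-1-yl)phenyl]prop-2-yn-1-one | CC(C)=CCc1cc(C(=O)C#Cc2ccc(F)c(/C=C\C(C)(C)O)c2)c(O)cc1OCOC | intermediate
16 | 2-{4-fluoro-3-[(Z)-3-hydroxy-3-methylbut-1-en-1-yl]phenyl}-7-(methoxymethoxy)-6-(3-methylbut-2-en-1-yl)-4H-chromen-4-one (not isolated) | CC(C)=CCc1cc2c(=O)cc(-c3ccc(F)c(/C=C\C(C)(C)O)c3)oc2cc1OCOC | intermediate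
17 | 2-(2,2-dimethyl-2H-chromen-6-yl)-7-(methoxymethoxy)-6-(3-methylbut-2-en-1-yl)-4H-chromen-4-one | CC(C)=CCc1cc2c(=O)cc(-c3ccc4c(c3)C=CC(C)(C)O4)oc2cc1OCOC | intermediate
18 | kanzonol E, 2-(2,2-dimethyl-2H-chromen-6-yl)-7-hydroxy-6-(3-methylbut-2-en-1-yl)-4H-chromen-4-one | CC(C)=CCc1cc2c(=O)cc(-c3ccc4c(c3)C=CC(C)(C)O4)oc2cc1O | target

**Step count**

Total: 10 steps. Longest linear sequence: 8 steps (steps 3, 4, 5, 6, 7, 8, 9, 10, from 5 to 18).

**Steps most likely to fail**

Step 9. Ring C may close in the 5-exo mode, or the fluoride displacement may be too slow for the moderate activation offered by the pyranone, so that alkoxide-induced degradation or base-induced migration of the prenyl double bond competes. The fallback sets out from aldehyde 4 (as its lithium phenoxide 12), gives up the late ring closure and builds ring D first by the classical aryl propargyl ether route; it comes back to the route at 17. 4-Hydroxybenzaldehyde would be O-alkylated with 3-chloro-3-methylbut-1-yne (K2CO3, KI, CuI cat., acetone, reflux) to 4-[(2-methylbut-3-yn-2-yl)oxy]benzaldehyde F1. Heating in N,N-diethylaniline at 190 °C should take this through propargyl Claisen rearrangement, 1,5-hydrogen shift and oxa-6π electrocyclisation to 2,2-dimethyl-2H-chromene-6-carbaldehyde F2. Ohira–Bestmann homologation (dimethyl (1-diazo-2-oxopropyl)phosphonate, K2CO3, MeOH) would give 6-ethynyl-2,2-dimethyl-2H-chromene F3. Its lithium acetylide (n-BuLi, THF, −78 °C) would be added to 12 as in step 7 to give the propargylic alcohol 2-[3-(2,2-dimethyl-2H-chromen-6-yl)-1-hydroxyprop-2-yn-1-yl]-5-(methoxymethoxy)-4-(3-methylbut-2-en-1-yl)phenol F4. MnO2 in CH2Cl2 would give the ynone 3-(2,2-dimethyl-2H-chromen-6-yl)-1-[2-hydroxy-4-(methoxymethoxy)-5-(3-methylbut-2-en-1-yl)phenyl]prop-2-yn-1-one F5, and K2CO3 in acetone would close ring C alone to give 17.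

Step 7. Addition to the aldehyde may stall because the ortho-phenoxide and the para-alkoxy group make the formyl carbon a poor electrophile, and the ortho-hydroxybenzylic alcohol may ionise on work-up. The fallback sets out from 4 and changes the bond made in the fragment union from the carbinol C–C bond to the aryl–alkyne bond; it comes back at 14 and bypasses steps 5 and 6. Aldehyde 4 would be treated with an excess of the small, cheap ethynylmagnesium bromide (3 equiv, THF, 0 °C) to give 2-(1-hydroxyprop-2-yn-1-yl)-5-(methoxymethoxy)-4-(3-methylbut-2-en-1-yl)phenol F6. This terminal alkyne would then be joined to aryl bromide 8 by Sonogashira coupling at room temperature (Pd(PhCN)2Cl2, P(t-Bu)3, CuI, i-Pr2NH, dioxane), the mild temperature being chosen to suppress cycloisomerisation of the free phenol onto the alkyne.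

Step 2. Transfer of the prenyl group may occur with allylic transposition to give the branched 1,1-dimethylallyl arene, or oxidative addition into the electron-rich aryl bromide may be slow enough for protodebromination to compete. The fallback sets out from 2 and replaces direct prenylation by allylation and olefin cross-metathesis; it comes back at 4. Stille coupling of 2 with allyltributylstannane (Pd(PPh3)4, DMF, 100 °C), for which the regiochemical question does not arise, would give 5-allyl-2-hydroxy-4-(methoxymethoxy)benzaldehyde F7. Cross-metathesis of F7 with 2-methylbut-2-ene (second-generation Grubbs catalyst, CH2Cl2, 40 °C) would convert the allyl group into the prenyl group.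

**Further compounds**

F1 | step 9 | 4-[(2-methylbut-3-yn-2-yl)oxy]benzaldehyde | O=Cc1ccc(OC(C)(C)C#C)cc1
F2 | step 9 | 2,2-dimethyl-2H-chromene-6-carbaldehyde | CC1(C)C=Cc2cc(C=O)ccc2O1
F3 | step 9 | 6-ethynyl-2,2-dimethyl-2H-chromene | CC1(C)C=Cc2cc(C#C)ccc2O1
F4 | step 9 | 2-[3-(2,2-dimethyl-2H-chromen-6-yl)-1-hydroxyprop-2-yn-1-yl]-5-(methoxymethoxy)-4-(3-methylbut-2-en-1-yl)phenol (racemic) | CC(C)=CCc1cc(C(O)C#Cc2ccc3c(c2)C=CC(C)(C)O3)c(O)cc1OCOC
F5 | step 9 | 3-(2,2-dimethyl-2H-chromen-6-yl)-1-[2-hydroxy-4-(methoxymethoxy)-5-(3-methylbut-2-en-1-yl)phenyl]prop-2-yn-1-one | CC(C)=CCc1cc(C(=O)C#Cc2ccc3c(c2)C=CC(C)(C)O3)c(O)cc1OCOC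
F6 | step 7 | 2-(1-hydroxyprop-2-yn-1-yl)-5-(methoxymethoxy)-4-(3-methylbut-2-en-1-yl)phenol (racemic) | CC(C)=CCc1cc(C(O)C#C)c(O)cc1OCOC
F7 | step 2 | 5-allyl-2-hydroxy-4-(methoxymethoxy)benzaldehyde | O=Cc1cc(CC=C)c(OCOC)cc1O
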